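## The problem

Compound 21 is an eremophilane: a decalin in which ring A (C1–C5, C10) and ring B (C5–C10) share the C5–C10 bond. It carries methyl groups on C4 and on the quaternary C5, an isopropylidene group on C7, and a C8 ketone cross-conjugated with C7=C11 on one side and the C9=C10–C1=C2 diene on the other. Ring A holds three contiguous stereocentres, C3 (S), C4 (R) and C5 (R), with the ester oxygen and both methyl groups on the same (β) face; a fourth, remote centre (6S) lies in the dienoate side chain and must be brought in unchanged. C5 is quaternary and bears no heteroatom, so it has to be set by C–C bond formation; C4 is vicinal and is best set in the same event, whereas C3 is an allylic carbinol that can still be inverted once C4 and C5 stand. The trienone is an extended Michael acceptor and is enolisable at C6 and at the isopropylidene methyls, the allylic dienoate is sensitive to base, nucleophiles and ionising acid, and the side-chain centre is allylic to the diene. The ester should therefore be attached last, and the finished chromophore should not meet strong base. The feature that invites a short construction is the C1=C2 alkene, flanked by the oxygen-bearing sp3 carbon C3 and by the sp2 carbon C10, which is β to the C8 carbonyl. Returning the C3 oxygen to C10 turns ring A into a 7-oxanorbornene, the signature of a furan Diels–Alder adduct in which the furan oxygen is the future ester oxygen.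

## Retrosynthesis

**Ester bond.** The first cut is the C3–O bond: 21 goes back to the 3α-alcohol 15 and the acid 20, to be joined with inversion at C3. A retentive acylation of a 3β-alcohol is the obvious neighbour, but the cycloaddition below can only place the C3 oxygen trans to the methyl groups, so inversion and esterification are merged into one step. Joining last also keeps the dienoate away from every basic step. Acid 20 is traced through ester 19 to aldehyde 17 and phosphonate 18, and 17 to the chiral-pool alcohol 16. The forward reaction must achieve clean SN2 displacement at a hindered allylic carbinol without allylic transposition.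

**Ring B unsaturation.** Alcohol 15 is taken back through 14 to the bridged hydroxy ketone 13 by two retro-eliminations: the C3 oxygen is returned to C10 (reverse of an E1cB opening), and C7=C11 is rehydrated to a tertiary alcohol on C11. Ketone 13 comes from diol 12 by adjusting the oxidation level at C8. The neighbouring option, attaching a three-carbon unit to C7 of the finished dienone by an aldol reaction, would need protection of the C3 alcohol and strong base on the dienone. Here C9=C10, C1=C2, the free C3 alcohol and the isopropylidene group all arise by elimination from one ketone. The cross-conjugated trienone is thereby reduced to a saturated, oxygen-bridged diol with one isolated alkene. The forward steps must oxidise C8 without opening the bridge early and dehydrate a tertiary aldol without retro-aldol cleavage.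

**Key disconnection.** Diol 12 is cut at C3–C4 and C5–C10, a retro-[4+2] that gives the furan 11 with an (E)-trisubstituted alkene on a four-carbon tether. Cuts that break only one ring bond leave the C3 oxygen, C4 and C5 to be installed separately. This one returns two rings, two C–C bonds, four stereocentres and the C3 oxygen from an acyclic precursor with two stereocentres. Two design choices were made for the substrate.
- The tether carries a free hydroxyl on C8 and a 2-hydroxypropan-2-yl group on C7, trans to each other. Both are equatorial in the chair-like tether, so together they choose the furan face, and the C7 group is already the latent isopropylidene unit.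
- The alkene is left unactivated. An activating carbonyl could sit only on C6, C14 or C15, all saturated in 21, and would have to be removed again. High pressure is used instead, and the carbonyl-activated variant is held in reserve.

The forward reaction must overcome a poor dienophile and a reversible addition, and the adduct must be handled cold.

**Tether.** Diol 11 goes back to ester 9 by removing the two methyl groups on C11, and 9 to hydroxy ester 5 and the allylic bromide 7 by cutting C6–C7. Opening an epoxide with an allylic organometallic reagent would risk transposition of the allyl unit and loss of alkene geometry. SN2 alkylation of an enolate with the (E)-bromide 7 transfers the geometry intact, and the resident C8 alkoxide of 5 sets C7 anti. The ester serves twice, first as the enolate precursor and then as the source of C11–C13. Bromide 7 comes from alcohol 6. The forward reaction must give high anti selectivity and C-alkylation without elimination.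

**Carbinol centre.** Hydroxy ester 5 goes back to keto ester 4 (C8–H bond, asymmetric hydrogenation) and 4 to acid 1 and the malonate equivalent 2 through 3 (C7–C8 bond). This is the only catalyst-controlled step; every later centre is derived from C8. The precursors are achiral and purchasable.

## Roads not taken

**Alternative 1:** The cut lies on both sides of C4 (C3–C4 and C4–C5). The precursor is the hydrindenedione mono-dithioketal A2, whose quaternary carbon comes from a proline-catalysed annulation. In the forward key step a selenium-stabilised ethyl anion adds to the cyclopentanone carbonyl, and activation at selenium makes C5 migrate, inserting a CH–CH3 unit and giving the cyclohexanone A1.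
- Merits: every step has precedent, the quaternary centre comes from a reliable asymmetric annulation, C4 is set by equilibration, and no special equipment is needed. Reduction of a C3 ketone from the α face would give the 3β-alcohol directly, so the ester could be made with retention. In that respect it is better than the chosen plan, which has to invert C3.
- Weak points: the migrating carbon must be the hindered quaternary one, and addition to a neopentyl ketone is slow. A1 still lacks C1=C2, whose introduction by dehydrogenation competes with enolisation toward C4. The C8 carbonyl has to be masked and unmasked, and C11–C13 still have to be attached.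
- Comparison: the chosen plan offers roughly half the length, and in 12 the C3 oxygen and the latent C1=C2 and C9=C10 unsaturation are already in place. It pays with one step beyond precedent.

**Alternative 2:** The cut is the biosynthetic one. The acyclic diphosphate A4 is ionised by recombinant aristolochene synthase with MgCl2, cyclised twice, and rearranged by a hydride shift and a methyl shift to (+)-aristolochene A3.
- Merits: both rings and the C4 and C5 methyl centres come from an achiral precursor in one step. No chemical route matches this economy, and the chosen plan cannot claim it.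
- Weak points: A3 has no oxygen. C8 is allylic and could be oxidised, and the C11 alkene would move into conjugation once the ketone exists. C3, however, is an unactivated methylene with no handle, and C1=C2 would have to be introduced by desaturation. Both call for selective enzymatic or directed C–H oxidation that cannot be planned with confidence, and enzyme and substrate supply lie outside ordinary laboratory practice.
- Comparison: the chosen plan builds the C3 oxygen in as the furan oxygen, the very atom this road cannot place.

**Alternative 3:** The cut is C1–C10. The precursor is the prochiral cyclohexadienone A6 carrying a (Z)-vinyl iodide side chain. Zerovalent palladium, generated from Pd(OAc)2 and PPh3, inserts into the C–I bond, and the vinylpalladium species adds to one of the two enone arms to close ring A; loss of hydride then gives A5.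
- Merits: the ring closure belongs to a well-known catalytic reaction class and is more certain than the cycloaddition of the chosen plan. A5 already shows the 1,9-dien-8-one and the C3 oxygen.
- Weak points: the choice between the two enone arms, which sets C5, rests on the two tether centres alone. A6 needs its own stereocontrolled synthesis of two adjacent centres next to a quaternary carbon. A5 has a surplus C6=C7 alkene that must be saturated selectively within a cross-conjugated trienone before C11–C13 can be attached. Its C3 oxygen is α, so the same inversion is still needed.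
- Comparison: the chosen plan sets C5 and C4 together from alkene geometry, needs no differentiation of enone arms, and carries C11–C13 from the start.

Key step: step 6

Remark: eremophilane numbering is used for all bicyclic and tricyclic compounds (C14 on C5, C15 on C4, C11–C13 on C7); β is the face of the two methyl groups and α the opposite face.
Assumption: compounds 1, 2, 6, 16 and 18 are purchasable, and adduct 12 does not revert at or below 0 °C within the hours needed to oxidise it.

## Route

Step 1
Reactants: 1 2-(furan-2-yl)acetic acid; 2 2,2-dimethyl-1,3-dioxane-4,6-dione (Meldrum's acid)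
Product: 4 ethyl 4-(furan-2-yl)-3-oxobutanoate, via acyl Meldrum's acid 3 (not isolated)
Conditions: DCC, DMAP, CH2Cl2, 0 °C → rt; filtration; then EtOH, reflux
Reagents that add atoms: ethanol, CCO
Why: C-acylation of Meldrum's acid by the carbodiimide-activated acid, then ethanolysis with loss of acetone and CO2, is a standard two-carbon homologation to a β-keto ester; both stages are near neutral and tolerate the furan.

Step 2
Reactants: 4 ethyl 4-(furan-2-yl)-3-oxobutanoate
Product: 5 ethyl (3R)-4-(furan-2-yl)-3-hydroxybutanoate
Conditions: RuCl2[(R)-BINAP] (0.5 mol %), H2 (50 atm), EtOH, 50 °C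
Reagents that add atoms: none
Why: Noyori asymmetric hydrogenation of a β-keto ester; the ester carbonyl chelates ruthenium and the (R)-BINAP ligand should deliver hydrogen to the face that gives the (3R)-alcohol, by analogy with simple 3-oxobutanoates, setting C8. The aromatic furan should not be reduced under these conditions.

Step 3
Reactants: 6 (E)-2-methylbut-2-en-1-ol
Product: 7 (E)-1-bromo-2-methylbut-2-ene
Conditions: PBr3 (0.4 equiv), Et2O, −10 → 0 °C
Reagents that add atoms: phosphorus tribromide, BrP(Br)Br
Why: Bromination of a primary allylic alcohol with PBr3 at low temperature proceeds by direct displacement and should leave the (E)-trisubstituted alkene in place.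

Step 4
Reactants: 5 ethyl (3R)-4-(furan-2-yl)-3-hydroxybutanoate; 7 (E)-1-bromo-2-methylbut-2-ene
Product: 9 ethyl (2R,4E)-2-[(1R)-2-(furan-2-yl)-1-hydroxyethyl]-4-methylhex-4-enoate, via dilithium dianion 8 (not isolated)
Conditions: LiN(i-Pr)2 (2.2 equiv), THF, −78 → −20 °C; then 7, DMPU, −78 → −10 °C
Reagents that add atoms: none
Why: Fráter–Seebach alkylation; the chelated alkoxide–enolate 8 is alkylated by SN2 at the primary allylic carbon (no transposition, E geometry kept) on the enolate face opposite the furylmethyl group. This gives the anti ester, in which the new C7 centre is (R) next to C8 (R).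

Step 5
Reactants: 9 ethyl (2R,4E)-2-[(1R)-2-(furan-2-yl)-1-hydroxyethyl]-4-methylhex-4-enoate
Product: 11 (2R,3R,5E)-1-(furan-2-yl)-3-(2-hydroxypropan-2-yl)-5-methylhept-5-en-2-ol, via methyl ketone 10 (not isolated)
Conditions: MeMgBr (5 equiv), THF, 0 °C → rt; aqueous work-up
Reagents that add atoms: methylmagnesium bromide, C[Mg]Br
Why: Double Grignard addition to the ester through ketone 10, after the first equivalent has deprotonated the hydroxyl group; the neighbouring magnesium alkoxide should disfavour enolisation, so C7 is kept.

Step 6
Reactants: 11 (2R,3R,5E)-1-(furan-2-yl)-3-(2-hydroxypropan-2-yl)-5-methylhept-5-en-2-ol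
Product: 12 (3R,4R,5R,7R,8R,10S)-3α,10α-epoxy-7βH-eremophil-1-ene-8β,11-diol (oxygen-bridged tricyclic diol)
Conditions: CH2Cl2 (0.05 M), 2,6-di-tert-butyl-4-methylphenol (trace), 14 kbar, 25 °C, 72 h; decompression at 0 °C, crude adduct used cold
Reagents that add atoms: none
Why: Proposed new method: an intramolecular furan Diels–Alder reaction of an unactivated trisubstituted alkene on an all-carbon four-atom tether is not known; the closest known types are high-pressure intramolecular furan cycloadditions of carbonyl-activated alkenes and thermal ones of unactivated alkenes on three-atom tethers. The addition is a concerted, asynchronous, suprafacial [4+2] process with strongly negative volumes of activation and reaction, so 14 kbar should speed it by orders of magnitude and move the otherwise unfavourable equilibrium to the adduct, which should stay intact while kept cold. Ring B closes as a six-membered carbocycle when C5 bonds to C10 through a chair-like tether, and ring A closes as the boat-shaped cyclohexene of a 7-oxanorbornene when C3 bonds to C4, the furan oxygen bridging C3 and C10. C4 and C5 are set by the (E)-alkene, which adds suprafacially so that the two methyl groups end cis. C3 and C10 follow from the tether, which can span C10 and C5 only on the exo side, syn to the oxygen bridge, so both methyls lie anti to the bridge and the C3 oxygen is α. The absolute sense comes from C7 and C8: in the chair the C8 hydroxyl and the bulky 2-hydroxypropan-2-yl group on C7 are trans-diequatorial, whereas attack on the other furan face would force both axial. Face selectivity is thus the only selectivity the step needs, regiochemistry being fixed by the tether, and the trans-vicinal substituents also favour the folded tether rotamers.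

Step 7
Reactants: 12 3α,10α-epoxy-7βH-eremophil-1-ene-8β,11-diol
Product: 13 (3R,4R,5R,7S,10S)-3α,10α-epoxy-11-hydroxy-7βH-eremophil-1-en-8-one
Conditions: Dess–Martin periodinane (1.2 equiv), NaHCO3, CH2Cl2, 0 °C
Reagents that add atoms: none
Why: Dess–Martin oxidation of the secondary C8 alcohol under buffered, non-basic conditions should leave the tertiary alcohol, the strained alkene and the still-closed oxygen bridge untouched; no new stereocentre is formed.

Step 8
Reactants: 13 3α,10α-epoxy-11-hydroxy-7βH-eremophil-1-en-8-one
Product: 15 (3R,4R,5R)-3α-hydroxyeremophila-1,7(11),9-trien-8-one, via bridged isopropylidene ketone 14 (not isolated)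
Conditions: Burgess reagent (1.3 equiv), toluene, 25 °C; short silica plug; then DBU (1.2 equiv), CH2Cl2, 0 → 25 °C
Reagents that add atoms: none
Why: Burgess dehydration of the tertiary β-hydroxy ketone should give the conjugated isopropylidene ketone 14, and any isopropenyl isomer would be brought into conjugation by DBU. DBU then removes a C9 proton and expels the C10–O bond by E1cB, which releases the strain of the 7-oxanorbornene and unveils C9=C10, C1=C2 and the C3 alcohol with its α configuration unchanged.

Step 9
Reactants: 16 (S)-2-methylbutan-1-ol
Product: 17 (S)-2-methylbutanal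
Conditions: TEMPO (10 mol %), PhI(OAc)2 (1.1 equiv), CH2Cl2, 0 °C → rt; washed and dried solution used at once
Reagents that add atoms: none
Why: Oxoammonium-mediated (TEMPO) oxidation of a primary alcohol stops at the aldehyde under nearly neutral conditions, which should protect the α-stereocentre from enolisation.

Step 10
Reactants: 17 (S)-2-methylbutanal; 18 triethyl 4-phosphonocrotonate
Product: 19 ethyl (2E,4E,6S)-6-methylocta-2,4-dienoate
Conditions: LiN(SiMe3)2 (1.05 equiv), THF, −78 → 0 °C
Reagents that add atoms: none
Why: Vinylogous Horner–Wadsworth–Emmons olefination; at low temperature the lithiated phosphonate should add to the aldehyde faster than it deprotonates it, giving the (2E,4E)-dienoate with the C6 centre intact.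

Step 11
Reactants: 19 ethyl (2E,4E,6S)-6-methylocta-2,4-dienoate
Product: 20 (2E,4E,6S)-6-methylocta-2,4-dienoic acid
Conditions: LiOH, THF–MeOH–H2O, rt; then 1 M HCl to pH 3
Reagents that add atoms: lithium hydroxide, [Li+].[OH-]
Why: Saponification of the ethyl ester at room temperature; the conjugated dienoate should not be deconjugated under these mild conditions.

Step 12
Reactants: 15 3α-hydroxyeremophila-1,7(11),9-trien-8-one; 20 (2E,4E,6S)-6-methylocta-2,4-dienoic acid
Product: 21 (3S,4R,5R)-8-oxoeremophila-1,7(11),9-trien-3β-yl (2E,4E,6S)-6-methylocta-2,4-dienoate
Conditions: PPh3 (2 equiv), DIAD (2 equiv), toluene, 0 °C → rt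
Reagents that add atoms: none
Why: Mitsunobu esterification with inversion; the alkoxyphosphonium ion of the 3α-alcohol is displaced by the carboxylate from the β face (SN2), which gives the 3β-ester cis to both methyl groups. The C4 hydrogen is cis to the leaving group, which excludes anti elimination, and the electron-poor dienone disfavours ionisation.

## Compound list

1 | 2-(furan-2-yl)acetic acid | OC(=O)Cc1ccco1 | starting material
2 | 2,2-dimethyl-1,3-dioxane-4,6-dione (Meldrum's acid) | CC1(C)OC(=O)CC(=O)O1 | starting material
3 | 5-[2-(furan-2-yl)-1-hydroxyethylidene]-2,2-dimethyl-1,3-dioxane-4,6-dione | CC1(C)OC(=O)C(=C(O)Cc2ccco2)C(=O)O1 | intermediate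
4 | ethyl 4-(furan-2-yl)-3-oxobutanoate | CCOC(=O)CC(=O)Cc1ccco1 | intermediate
5 | ethyl (3R)-4-(furan-2-yl)-3-hydroxybutanoate | CCOC(=O)C[C@H](O)Cc1ccco1 | intermediate
6 | (E)-2-methylbut-2-en-1-ol | C/C=C(\C)CO | starting material
7 | (E)-1-bromo-2-methylbut-2-ene | C/C=C(\C)CBr | intermediate
8 | dilithium alkoxide–enolate of 5 | [Li+].[Li+].CCOC([O-])=C[C@H]([O-])Cc1ccco1 | intermediate
9 | ethyl (2R,4E)-2-[(1R)-2-(furan-2-yl)-1-hydroxyethyl]-4-methylhex-4-enoate | c1coc(c1)C[C@@H](O)[C@H](C(=O)OCC)C/C(C)=C/C | intermediate
10 | (3R,5E)-3-[(1R)-2-(furan-2-yl)-1-hydroxyethyl]-5-methylhept-5-en-2-one | c1coc(c1)C[C@@H](O)[C@H](C(C)=O)C/C(C)=C/C | intermediate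
11 | (2R,3R,5E)-1-(furan-2-yl)-3-(2-hydroxypropan-2-yl)-5-methylhept-5-en-2-ol | c1coc(c1)C[C@@H](O)[C@H](C(C)(C)O)C/C(C)=C/C | intermediate
12 | (3R,4R,5R,7R,8R,10S)-3α,10α-epoxy-7βH-eremophil-1-ene-8β,11-diol | C[C@H]1[C@H]2C=C[C@@]3(O2)C[C@@H](O)[C@H](C(C)(C)O)C[C@]13C | intermediate
13 | (3R,4R,5R,7S,10S)-3α,10α-epoxy-11-hydroxy-7βH-eremophil-1-en-8-one | C[C@H]1[C@H]2C=C[C@@]3(O2)CC(=O)[C@H](C(C)(C)O)C[C@]13C | intermediate
14 | (3R,4R,5R,10S)-3α,10α-epoxyeremophila-1,7(11)-dien-8-one | C[C@H]1[C@H]2C=C[C@@]3(O2)CC(=O)C(=C(C)C)C[C@]13C | intermediate
15 | (3R,4R,5R)-3α-hydroxyeremophila-1,7(11),9-trien-8-one | O[C@@H]1C=CC2=CC(=O)C(=C(C)C)C[C@]2(C)[C@H]1C | intermediate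
16 | (S)-2-methylbutan-1-ol | CC[C@H](C)CO | starting material
17 | (S)-2-methylbutanal | CC[C@H](C)C=O | intermediate
18 | triethyl 4-phosphonocrotonate [ethyl (E)-4-(diethoxyphosphoryl)but-2-enoate] | CCOC(=O)/C=C/CP(=O)(OCC)OCC | starting material
19 | ethyl (2E,4E,6S)-6-methylocta-2,4-dienoate | CC[C@H](C)/C=C/C=C/C(=O)OCC | intermediate
20 | (2E,4E,6S)-6-methylocta-2,4-dienoic acid | CC[C@H](C)/C=C/C=C/C(=O)O | intermediate
21 | (3S,4R,5R)-8-oxoeremophila-1,7(11),9-trien-3β-yl (2E,4E,6S)-6-methylocta-2,4-dienoate | CC[C@H](C)/C=C/C=C/C(=O)O[C@H]1C=CC2=CC(=O)C(=C(C)C)C[C@]2(C)[C@H]1C | target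

## Step count and least certain steps

Total step count: 12. Longest linear sequence: 8 steps (steps 1, 2, 4, 5, 6, 7, 8 and 12, from acid 1).

**Step 6 (key step, beyond known chemistry).** The most likely failure is that the cycloaddition does not advance far enough even under pressure, or that the adduct reverts during decompression and work-up, because an unactivated trisubstituted alkene lowers neither the barrier nor the free energy of the adduct. Incomplete discrimination of the two furan faces is the second concern. Known chemistry is available if the alkene is made part of an enone, at the price of a later deoxygenation at C6 and a late aldol to bring in C11–C13. This fallback sets out from 5 and returns to the route at 15.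
- Silylation of 5 (TBSCl, imidazole) gives ethyl (3R)-3-(tert-butyldimethylsilyloxy)-4-(furan-2-yl)butanoate F1.
- Me(MeO)NH·HCl with i-PrMgCl gives the Weinreb amide F2.
- (E)-But-2-en-2-yllithium, from (E)-2-bromobut-2-ene and t-BuLi, gives the tigloyl ketone F3, whose carbonyl carbon is now C6.
- The Lewis acid-promoted intramolecular furan Diels–Alder reaction of such tether enones is an established reaction type; MeAlCl2 (1.1 equiv, CH2Cl2, −78 °C) should give the 6-oxo adduct F4 with the silyloxy group pseudo-equatorial.
- NaBH4 then gives the C6 alcohol F5, and NaH/CS2/MeI its xanthate F6.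
- Bu3SnH with Et3B and air at room temperature (Barton–McCombie deoxygenation) gives the bridged silyl ether F7.
- Bu4NF frees the alcohol F8, and Dess–Martin oxidation gives the ketone F9.
- DBU opens the bridge to the 3α-hydroxy dienone F10, and TBSCl/imidazole protects it as the silyl ether F11.
- Deprotonation at C7 with LiN(i-Pr)2 at −78 °C, transmetallation with ZnCl2 and addition of acetone give the aldol F12.
- MsCl/Et3N followed by DBU gives the isopropylidene silyl ether F13, and HF·pyridine returns 15.

**Step 12.** The most likely failure is incomplete inversion: the hindered allylic carbinol may react slowly, or the activated alcohol may be attacked at C1 with allylic shift. The fallback replaces substitution by an oxidation–reduction sequence; it sets out from 15 and returns at 21.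
- Dess–Martin oxidation gives the 3,8-dione F14.
- NaBH4/CeCl3 in MeOH at −78 °C (Luche conditions) should reduce the C3 carbonyl first, since the C8 carbonyl is cross-conjugated and shielded by the isopropylidene group. Hydride should arrive from the α face, away from both methyl groups, to give the 3β-alcohol F15.
- Acylation of F15 with 20 (2,4,6-trichlorobenzoyl chloride, Et3N, DMAP; Yamaguchi conditions) then gives 21 with retention.

**Step 8.** The most likely failure is opening of the oxygen bridge before dehydration is complete, so that the freed C3 hydroxyl competes for the dehydrating agent; retro-aldol loss of the three-carbon unit is the second concern. The fallback changes the order of events so that dehydration is the last operation, on a substrate without a free secondary alcohol; it sets out from 13 and returns at 21.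
- DBU alone at 0 °C opens the bridge to the 3α,11-diol F16.
- Mitsunobu esterification with 20 acts only on the secondary alcohol and gives the 11-hydroxy ester F17.
- Burgess reagent (or MsCl/Et3N followed by DBU) then dehydrates F17 to 21.

**Step 4.** The most likely failure is proton transfer or O-alkylation in place of C-alkylation, or erosion of the anti selectivity if the chelate is not maintained. The fallback forms the C6–C7 bond by sigmatropic rearrangement instead of substitution; it sets out from 5 and returns at 11.
- Transesterification of 5 with 3-methylbut-3-en-2-ol (Ti(Oi-Pr)4, cat.) gives the allylic ester F18.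
- The dianion Ireland–Claisen rearrangement (LiN(i-Pr)2, 2.3 equiv, THF, −78 °C → reflux) should deliver the anti acid F19; the (E)-alkene follows from the chair transition state.
- Me3SiCHN2 gives the methyl ester F20, and MeMgBr gives 11.

## Further compounds

F1 | step 6 | ethyl (3R)-3-(tert-butyldimethylsilyloxy)-4-(furan-2-yl)butanoate | CCOC(=O)C[C@H](O[Si](C)(C)C(C)(C)C)Cc1ccco1
F2 | step 6 | (3R)-3-(tert-butyldimethylsilyloxy)-4-(furan-2-yl)-N-methoxy-N-methylbutanamide | CON(C)C(=O)C[C@H](O[Si](C)(C)C(C)(C)C)Cc1ccco1
F3 | step 6 | (2E,6R)-6-(tert-butyldimethylsilyloxy)-7-(furan-2-yl)-3-methylhept-2-en-4-one | C/C=C(\C)C(=O)C[C@H](O[Si](C)(C)C(C)(C)C)Cc1ccco1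
F4 | step 6 | 8β-(tert-butyldimethylsilyloxy)-3α,10α-epoxy-11,12,13-trinoreremophil-1-en-6-one | C[C@H]1[C@H]2C=C[C@@]3(O2)C[C@@H](O[Si](C)(C)C(C)(C)C)CC(=O)[C@]13C
F5 | step 6 | 8β-(tert-butyldimethylsilyloxy)-3α,10α-epoxy-11,12,13-trinoreremophil-1-en-6-ol (either C6 epimer) | C[C@H]1[C@H]2C=C[C@@]3(O2)C[C@@H](O[Si](C)(C)C(C)(C)C)CC(O)[C@]13C
F6 | step 6 | O-[8β-(tert-butyldimethylsilyloxy)-3α,10α-epoxy-11,12,13-trinoreremophil-1-en-6-yl] S-methyl dithiocarbonate | C[C@H]1[C@H]2C=C[C@@]3(O2)C[C@@H](O[Si](C)(C)C(C)(C)C)CC(OC(=S)SC)[C@]13C
F7 | step 6 | 8β-(tert-butyldimethylsilyloxy)-3α,10α-epoxy-11,12,13-trinoreremophil-1-ene | C[C@H]1[C@H]2C=C[C@@]3(O2)C[C@@H](O[Si](C)(C)C(C)(C)C)CC[C@]13C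
F8 | step 6 | 3α,10α-epoxy-11,12,13-trinoreremophil-1-en-8β-ol | C[C@H]1[C@H]2C=C[C@@]3(O2)C[C@@H](O)CC[C@]13C
F9 | step 6 | 3α,10α-epoxy-11,12,13-trinoreremophil-1-en-8-one | C[C@H]1[C@H]2C=C[C@@]3(O2)CC(=O)CC[C@]13C
F10 | step 6 | 3α-hydroxy-11,12,13-trinoreremophila-1,9-dien-8-one | O[C@@H]1C=CC2=CC(=O)CC[C@]2(C)[C@H]1C
F11 | step 6 | 3α-(tert-butyldimethylsilyloxy)-11,12,13-trinoreremophila-1,9-dien-8-one | CC(C)(C)[Si](C)(C)O[C@@H]1C=CC2=CC(=O)CC[C@]2(C)[C@H]1C
F12 | step 6 | 3α-(tert-butyldimethylsilyloxy)-11-hydroxyeremophila-1,9-dien-8-one (either C7 epimer) | CC(C)(C)[Si](C)(C)O[C@@H]1C=CC2=CC(=O)C(C(C)(C)O)C[C@]2(C)[C@H]1C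
F13 | step 6 | 3α-(tert-butyldimethylsilyloxy)eremophila-1,7(11),9-trien-8-one | CC(C)(C)[Si](C)(C)O[C@@H]1C=CC2=CC(=O)C(=C(C)C)C[C@]2(C)[C@H]1C
F14 | step 12 | eremophila-1,7(11),9-triene-3,8-dione | O=C1C=CC2=CC(=O)C(=C(C)C)C[C@]2(C)[C@H]1C
F15 | step 12 | 3β-hydroxyeremophila-1,7(11),9-trien-8-one | O[C@H]1C=CC2=CC(=O)C(=C(C)C)C[C@]2(C)[C@H]1C
F16 | step 8 | 3α,11-dihydroxy-7βH-eremophila-1,9-dien-8-one | O[C@@H]1C=CC2=CC(=O)[C@H](C(C)(C)O)C[C@]2(C)[C@H]1C
F17 | step 8 | 11-hydroxy-8-oxo-7βH-eremophila-1,9-dien-3β-yl (2E,4E,6S)-6-methylocta-2,4-dienoate | CC[C@H](C)/C=C/C=C/C(=O)O[C@H]1C=CC2=CC(=O)[C@H](C(C)(C)O)C[C@]2(C)[C@H]1C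
F18 | step 4 | 3-methylbut-3-en-2-yl (3R)-4-(furan-2-yl)-3-hydroxybutanoate (either configuration at the ester carbinol carbon) | CC(OC(=O)C[C@H](O)Cc1ccco1)C(C)=C
F19 | step 4 | (2R,4E)-2-[(1R)-2-(furan-2-yl)-1-hydroxyethyl]-4-methylhex-4-enoic acid | c1coc(c1)C[C@@H](O)[C@H](C(=O)O)C/C(C)=C/C
F20 | step 4 | methyl (2R,4E)-2-[(1R)-2-(furan-2-yl)-1-hydroxyethyl]-4-methylhex-4-enoate | c1coc(c1)C[C@@H](O)[C@H](C(=O)OC)C/C(C)=C/C
A1 | alternative 1 | 8,8-(ethane-1,2-diyldisulfanediyl)-11,12,13-trinoreremophil-9-en-3-one (4β,5β-dimethyl) | O=C1CCC2=CC3(CC[C@]2(C)[C@H]1C)SCCS3
A2 | alternative 1 | 7a-methyl-2,3,7,7a-tetrahydro-1H-indene-1,5(6H)-dione 5-(1,3-dithiolane), enantiomer with the eremophilane configuration at the quaternary carbon | O=C1CCC2=CC3(CC[C@]12C)SCCS3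
A3 | alternative 2 | (+)-aristolochene, (4S,5R,7S)-eremophila-9,11-diene | C[C@H]1CCCC2=CC[C@@H](C[C@]12C)C(C)=C
A4 | alternative 2 | (2E,6E)-farnesyl diphosphate | CC(C)=CCC/C(C)=C/CC/C(C)=C/COP(O)(=O)OP(O)(O)=O
A5 | alternative 3 | 3α-(tert-butyldimethylsilyloxy)-11,12,13-trinoreremophila-1,6,9-trien-8-one | CC(C)(C)[Si](C)(C)O[C@@H]1C=CC2=CC(=O)C=C[C@]2(C)[C@H]1C
A6 | alternative 3 | 4-[(2R,3S,4Z)-3-(tert-butyldimethylsilyloxy)-5-iodopent-4-en-2-yl]-4-methylcyclohexa-2,5-dien-1-one | CC(C)(C)[Si](C)(C)O[C@H](/C=C\I)[C@H](C)C1(C)C=CC(=O)C=C1
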